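The ratio to start from is 1.85: in the amber run, the rate of product formation between 33 min and 53 min over the rate between 1.9 min and 17 min. The amber rate climbs from 0.132 mM min⁻¹ to 0.245 mM min⁻¹ while starting material is being consumed, so product seems to feed its own formation (autocatalysis). The next charge hangs on how the free catalyst shares the rate with that feed. The candidate is the ochre run: amber's charge of starting material and partner, with twice the free catalyst.

| flask | starting material | partner | free catalyst | time |
|---|---|---|---|---|
| red | 50.0 mM | 150 mM | 0.500 mM |  |
| green | 30.0 mM | 130 mM | 0.500 mM |  |
| blue | 50.0 mM | 150 mM | 0.750 mM |  |
| amber | 25.0 mM | 150 mM | 0.500 mM |  |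
| ochre | 25.0 mM | 150 mM | 1.00 mM | 53 min |

- red run (time / min: [product] / mM): 1.9: 0.9; 5.8: 1.2; 11: 2.3; 17: 3.9; 25: 6.4; 33: 11.8; 43: 18.0; 53: 23.0
- green run (time / min: [product] / mM): 1.9: 0.3; 5.8: 1.9; 11: 2.1; 17: 3.6; 25: 4.9; 33: 6.7; 43: 9.6; 53: 13.3
- blue run (time / min: [product] / mM): 1.9: 0.7; 5.8: 1.4; 11: 3.2; 17: 6.6; 25: 10.0; 33: 15.7; 43: 22.3; 53: 30.0
- amber run (time / min: [product] / mM): 1.9: 0.4; 5.8: 0.8; 11: 2.0; 17: 2.4; 25: 4.2; 33: 6.5; 43: 8.5; 53: 11.4

(each reading ± 0.5 mM)

- Overall: starting material + partner -> product, with free catalyst as catalyst.
- Constant volume, constant temperature.
- The analysis sees a species whether free or bound.
- An order is taken over about fifteen percent of the charge, up and down.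

- the exponent of [starting material] in the starting rate at the charge of the red run (at the point where two percent of the starting material have become product) (one fixed amount of product, the same in the runs compared)
- the exponent of [partner] in the starting rate at the charge of the red run (at the point where two percent of the starting material have become product)
- the green run starts with 20.0 mM less of starting material and of partner than the red run, and with no product. Compared where both hold the same amount of starting material, once fifteen percent of what the green run was charged with has turned into product, is the green run faster, slower or alike (within a tenth)?
- product in the ochre run at 53 min, as a share of the starting material charged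

The reckoning made here, apart from the forecast, writes the amber rate as a base rate plus a gain times the product held, and neglects consumption. The two amber rates, taken at mean products of 1.40 mM and 8.95 mM, give a gain of 0.0149 min⁻¹ and a base rate of 0.112 mM min⁻¹. Base over gain, as a fraction of the charge, is the crossing share 29.9%: the share of the charge standing as product at which the product-fed rate equals the base rate. It is a reading, and a rough one: the scatter of the readings puts 0.0468 mM min⁻¹ on the early rate.

Assume that the doubled catalyst doubles the base rate and leaves the gain. The ochre crossing share then moves to 59.9%. Integrating base plus gain times product over 53 min, still with consumption neglected, gives the ochre run a share of 72.1%, above the 45.6% read from the amber run at the same time. On that margin the decision is to charge the ochre run with the catalyst doubled and leave starting material, partner and time as they stand.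

The forecast, from the same runs, gives exponents of 0.7 for starting material and 0.2 for partner, calls the green run slower, and puts the ochre run at 75%. It reads the curves as the reckoning here does, “so product appears to promote reaction”, and its ochre share stands higher than the reckoning's 72.1%.

The flask follows this scheme:

    free catalyst + starting material → catalyst-substrate complex (45.30 M⁻¹ min⁻¹)
    catalyst-substrate complex + partner → loaded catalyst (87.00 M⁻¹ min⁻¹)
    loaded catalyst → product + free catalyst (0.4596 min⁻¹)
    starting material + partner + product → 2 product (15.78 M⁻² min⁻¹)
    2 partner ⇌ idle reagent dimer, settled at all times (14.10 M⁻¹)

The ochre run gives 73.1% of its charge, the exponents are 0.34 and 0.16, and the green run is slower. The amber rate over the red rate at equal product made is 0.78, on half the starting material. The ochre share stands above its reckoned crossing share of 59.9%. The crossing share serves the green run too: at the comparison point, green holds 4.50 mM of product and red 24.5 mM, with equal starting material and partner. Amber's 29.9% then gives the green rate over the red rate as 0.375, and the flask's ratio is 0.38.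

(The data were computed from invented constants; the scatter is artificial.)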